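**Retrosynthetic overview**
1. The enol ether C14=C15 is unveiled last by lactol dehydration, after ring B of a Δ7-6-ketone has been oxidised (6β-OH-directed β-face dihydroxylation at C7/C8, 7-acetylation, oxidation at C6).
2. Key disconnection: the γ-lactone ring C13–C14–C15(=O)–O16–C16 of spirolactone 14 (the dihydrofuran at the lactone level) is cut at C15–O16 and C14–C13, giving spiro-tetrahydrofuran alcohol 11 and a two-carbon diazoacetyl unit.
3. Enabling feature: C13, the spiro atom shared by the tetrahydrofuran (O9, C9, C11, C12, C13) and the dihydrofuran (C13, C14, C15, O16, C16), is a tertiary ether carbon. In 11 it carries one hydrogen, activated by O9 and lying 1,5 to a carbenoid at C14 hung on O16, so C–H insertion builds the quaternary centre with retention.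
4. The tetrahydrofuran (O9–C9 bond) comes from the C13 alkoxyl radical by 1,5-hydrogen transfer from C9. C13 is set by asymmetric hydrogenation of a hydroxyacetone side chain obtained by degrading (+)-larixol, which supplies rings A and B with C5 and C10.
5. Ring order: A/B (chiral pool), tetrahydrofuran (step 6), lactone ring (step 8), its conversion to the dihydrofuran (steps 9, 10, 13, 14).

Key step: step 8

Assumption: (+)-larixol and glyoxylic acid chloride p-toluenesulfonylhydrazone are taken as purchasable; atom numbers follow the labdane skeleton, with O9 and O16 the oxygens on C9 and C16.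

**Step 1**
Reactants: 1 (+)-larixol
Product: 2 6α-hydroxy-14,15-dinorlabd-8(17)-en-13-one
Conditions: KMnO4, acetone/H2O, 0 °C
Reagents that add atoms: none
Why: Permanganate degradation of the tertiary allylic alcohol (dihydroxylation of the monosubstituted vinyl group, then glycol-type cleavage of C13–C14) should leave the C13 methyl ketone while the hindered C8=C17 alkene reacts more slowly, and no stereocentre is formed.

**Step 2**
Reactants: 2 6α-hydroxy-14,15-dinorlabd-8(17)-en-13-one
Product: 4 14,15-dinorlabd-7-ene-6,13-dione, via exocyclic enone 3 (not isolated)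
Conditions: Dess–Martin periodinane, CH2Cl2, 25 °C; then DBU, 25 °C
Reagents that add atoms: none
Why: Dess–Martin oxidation of the 6α-alcohol gives the β,γ-unsaturated 6-ketone, which DBU should move into conjugation through the C7 dienolate, the trans ring fusion at C5 and the equatorial side chain at C9 being the stable arrangements.

**Step 3**
Reactants: 4 14,15-dinorlabd-7-ene-6,13-dione
Product: 7 16-hydroxy-14,15-dinorlabd-7-ene-6,13-dione, via silyl enol ether 5 (not isolated), via silyloxy ketone 6 (not isolated)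
Conditions: LiN(i-Pr)2 (commercial solution), Me3SiCl, THF, −78 °C; mCPBA, NaHCO3, CH2Cl2, −20 °C; 1 M HCl, THF, 0 °C
Reagents that add atoms: mCPBA, O=C(OO)c1cccc(Cl)c1; chlorotrimethylsilane, C[Si](C)(C)Cl (silicon stays only in 5 and 6)
Why: Kinetic deprotonation should take the unhindered C16 methyl protons (the enone offers only the shielded ring-fusion C5–H and slower γ-protons) and Rubottom oxidation of the terminal silyl enol ether then places the hydroxyl on C16, no stereocentre being formed.

**Step 4**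
Reactants: 7 16-hydroxy-14,15-dinorlabd-7-ene-6,13-dione
Product: 8 (13R)-13,16-dihydroxy-14,15-dinorlabd-7-en-6-one
Conditions: RuBr2[(R)-BINAP] (1 mol%), H2 (50 atm), MeOH, 30 °C
Reagents that add atoms: none
Why: Noyori asymmetric hydrogenation of an α-hydroxy ketone, in which the C16 hydroxyl and the C13 carbonyl chelate divalent ruthenium and the (R)-BINAP ligand fixes the face of hydride delivery, should set the (13R) carbinol in the sense known for hydroxyacetone while the non-chelating, hindered enone is left alone.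

**Step 5**
Reactants: 8 (13R)-13,16-dihydroxy-14,15-dinorlabd-7-en-6-one
Product: 9 (13R)-16-benzoyloxy-13-hydroxy-14,15-dinorlabd-7-en-6-one
Conditions: BzCl (1.05 equiv), 2,4,6-collidine, CH2Cl2, −78 to 0 °C
Reagents that add atoms: benzoyl chloride, O=C(Cl)c1ccccc1
Why: Selective acylation of the primary hydroxyl over the secondary one leaves O13 alone free for the next step and gives C16 an acyloxy group that slows β-scission.

**Step 6**
Reactants: 9 (13R)-16-benzoyloxy-13-hydroxy-14,15-dinorlabd-7-en-6-one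
Product: 10 (13R)-16-benzoyloxy-9α,13-epoxy-14,15-dinorlabd-7-en-6-one
Conditions: PhI(OAc)2, I2, cyclohexane/CH2Cl2, visible light, 25 °C
Reagents that add atoms: none
Why: In this Suárez hypoiodite reaction the C13 alkoxyl radical takes its only δ-hydrogen, the allylic tertiary C9–H, by 1,5-hydrogen transfer and the oxidised C9 centre is closed by O13 to the tetrahydrofuran, which should place oxygen on the α-face of C9 from which hydrogen left because the β-face is screened by the C10 methyl group, C13 being untouched.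

**Step 7**
Reactants: 10 (13R)-16-benzoyloxy-9α,13-epoxy-14,15-dinorlabd-7-en-6-one
Product: 11 (13R)-9α,13-epoxy-16-hydroxy-14,15-dinorlabd-7-en-6-one
Conditions: K2CO3 (0.2 equiv), MeOH, 25 °C
Reagents that add atoms: none
Why: Base-catalysed methanolysis of the benzoate frees the primary C16 alcohol without harming the γ-alkoxy enone, which has no γ-hydrogen left for elimination.

**Step 8**
Reactants: 11 (13R)-9α,13-epoxy-16-hydroxy-14,15-dinorlabd-7-en-6-one
Product: 14 (13S)-9α,13-epoxy-6-oxolabd-7-en-15,16-olide, via tosylhydrazone ester 12 (not isolated), via diazoacetate 13 (not isolated)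
Conditions: TsNHN=CHCOCl, PhNMe2, CH2Cl2, 0 °C; Et3N, 0 °C; cold aqueous wash; crude 13 added slowly to Rh2(NHCOCH3)4 (1 mol%), CH2Cl2, 40 °C
Reagents that add atoms: glyoxylic acid chloride p-toluenesulfonylhydrazone, Cc1ccc(cc1)S(=O)(=O)NN=CC(Cl)=O
Why: Acylation of O16 by the hydrazone acid chloride and triethylamine-induced loss of p-toluenesulfinate (Bamford–Stevens-type) give diazoacetate 13 and with it the C15–O16 bond, after which the dirhodium carbenoid at C14 inserts into the C13–H bond through a concerted three-centre transition state and forms the C14–C13 bond. The closest known reaction type is the dirhodium carboxamidate-catalysed synthesis of γ-lactones from alkyl diazoacetates by insertion into a C–H bond next to an ether oxygen. The lactone ring (C13, C14, C15, O16, C16) closes by 1,5 C–H insertion through a five-membered transition state. The one new stereocentre, quaternary C13, is controlled by the substrate alone, since insertion goes with retention and the (13R) C–H centre of step 4 becomes the (13S) spiro centre with C14 on the face that held hydrogen. The step needs site selectivity for C13–H over the C16 and C12 methylene C–H bonds and over attack of the carbenoid on the lone pairs of O9, which should be secured because the tertiary C13–H bond is the most hydridic one (α to O9), is the only one that closes a five-membered ring, and the electron-rich acetamidate ligands make the carbenoid selective for insertion over ylide formation. The enone and all ring C–H bonds lie out of reach of the tethered carbenoid.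

**Step 9**
Reactants: 14 (13S)-9α,13-epoxy-6-oxolabd-7-en-15,16-olide
Product: 15 (13S)-9α,13:15,16-diepoxylabd-7-ene-6β,15-diol
Conditions: i-Bu2AlH (4 equiv), CH2Cl2, −78 °C; aqueous KNaC4H4O6 (potassium sodium tartrate)
Reagents that add atoms: none
Why: Hydride reduction stops the lactone at the lactol (C15 epimers, of no consequence) and reduces the enone 1,2 from the α-face, the β-face of C6 being blocked by the axial methyl groups on C4 and C10, which should give the axial 6β-allylic alcohol needed as directing group.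

**Step 10**
Reactants: 15 (13S)-9α,13:15,16-diepoxylabd-7-ene-6β,15-diol
Product: 17 (13S)-9α,13:15,16-diepoxy-15-methoxylabdane-6β,7β,8β-triol, via osmate ester 16 (not isolated)
Conditions: OsO4 (1.05 equiv), TMEDA, CH2Cl2, −78 °C; then HCl, MeOH, 25 °C
Reagents that add atoms: osmium tetroxide, O=[Os](=O)(=O)=O; methanol, CO
Why: In this hydrogen-bond-directed syn-dihydroxylation the axial 6β-hydroxyl binds the OsO4·TMEDA complex and delivers both oxygens to the β-face of C7=C8 (the α-face is also covered by the axial C9–O bond and the spiro rings), which should set 7β-OH and 8β-OH with the C8 methyl α, and methanolic HCl then cleaves the osmate ester and turns the lactol into its methyl acetal.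

**Step 11**
Reactants: 17 (13S)-9α,13:15,16-diepoxy-15-methoxylabdane-6β,7β,8β-triol
Product: 18 (13S)-7β-acetoxy-9α,13:15,16-diepoxy-15-methoxylabdane-6β,8β-diol
Conditions: Ac2O, pyridine, DMAP (cat), 0 °C
Reagents that add atoms: acetic anhydride, CC(=O)OC(C)=O
Why: Acetylation should take only the equatorial secondary 7β-hydroxyl, since the axial 6β-hydroxyl is buried between the axial methyl groups on C4 and C10 and the 8β-hydroxyl is tertiary.

**Step 12**
Reactants: 18 (13S)-7β-acetoxy-9α,13:15,16-diepoxy-15-methoxylabdane-6β,8β-diol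
Product: 19 (13S)-7β-acetoxy-9α,13:15,16-diepoxy-8β-hydroxy-15-methoxylabdan-6-one
Conditions: Dess–Martin periodinane, NaHCO3, CH2Cl2, 25 °C
Reagents that add atoms: none
Why: Dess–Martin oxidation of the hindered axial 6β-alcohol gives the 6-ketone under buffered conditions, the equatorial 7β-acetate being the stable epimer next to the carbonyl and the acetal shielding C15 from oxidation.

**Step 13**
Reactants: 19 (13S)-7β-acetoxy-9α,13:15,16-diepoxy-8β-hydroxy-15-methoxylabdan-6-one
Product: 20 (13S)-7β-acetoxy-9α,13:15,16-diepoxy-8β,15-dihydroxylabdan-6-one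
Conditions: AcOH/THF/H2O (3:1:1), 40 °C
Reagents that add atoms: water, O
Why: Mild acid hydrolysis of the cyclic methyl acetal through the C15 oxocarbenium ion returns the lactol under conditions that leave the α-acetoxy ketone and the tertiary alcohol alone.

**Step 14**
Reactants: 20 (13S)-7β-acetoxy-9α,13:15,16-diepoxy-8β,15-dihydroxylabdan-6-one
Product: 21 (13S)-7β-acetoxy-9α,13:15,16-diepoxy-8β-hydroxylabd-14-en-6-one
Conditions: MsCl, Et3N, CH2Cl2, −30 to 25 °C; NaHCO3 work-up, Et3N-deactivated silica
Reagents that add atoms: none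
Why: Sulfonylation of the lactol hydroxyl and amine-mediated loss of methanesulfonate across C14–C15 (lactol dehydration to a 2,3-dihydrofuran) should form the enol ether under basic conditions that spare the acid-labile allylic ether centre C13, the tertiary 8-hydroxyl being too hindered to react.

**Compound list**
1 | (+)-larixol (labda-8(17),14-diene-6α,13S-diol) | C=C1C[C@H](O)[C@H]2C(C)(C)CCC[C@]2(C)[C@H]1CC[C@](C)(O)C=C | starting material
2 | 6α-hydroxy-14,15-dinorlabd-8(17)-en-13-one | C=C1C[C@H](O)[C@H]2C(C)(C)CCC[C@]2(C)[C@H]1CCC(C)=O | intermediate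
3 | 14,15-dinorlabd-8(17)-ene-6,13-dione | C=C1CC(=O)[C@H]2C(C)(C)CCC[C@]2(C)[C@H]1CCC(C)=O | intermediate
4 | 14,15-dinorlabd-7-ene-6,13-dione | CC1=CC(=O)[C@H]2C(C)(C)CCC[C@]2(C)[C@H]1CCC(C)=O | intermediate
5 | 13-trimethylsilyloxy-14,15-dinorlabda-7,13(16)-dien-6-one | CC1=CC(=O)[C@H]2C(C)(C)CCC[C@]2(C)[C@H]1CCC(=C)O[Si](C)(C)C | intermediate
6 | 16-trimethylsilyloxy-14,15-dinorlabd-7-ene-6,13-dione | CC1=CC(=O)[C@H]2C(C)(C)CCC[C@]2(C)[C@H]1CCC(=O)CO[Si](C)(C)C | intermediate
7 | 16-hydroxy-14,15-dinorlabd-7-ene-6,13-dione | CC1=CC(=O)[C@H]2C(C)(C)CCC[C@]2(C)[C@H]1CCC(=O)CO | intermediate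
8 | (13R)-13,16-dihydroxy-14,15-dinorlabd-7-en-6-one | CC1=CC(=O)[C@H]2C(C)(C)CCC[C@]2(C)[C@H]1CC[C@H](CO)O | intermediate
9 | (13R)-16-benzoyloxy-13-hydroxy-14,15-dinorlabd-7-en-6-one | CC1=CC(=O)[C@H]2C(C)(C)CCC[C@]2(C)[C@H]1CC[C@H](COC(=O)c3ccccc3)O | intermediate
10 | (13R)-16-benzoyloxy-9α,13-epoxy-14,15-dinorlabd-7-en-6-one | CC1=CC(=O)[C@H]2C(C)(C)CCC[C@]2(C)[C@@]13CC[C@H](COC(=O)c4ccccc4)O3 | intermediate
11 | (13R)-9α,13-epoxy-16-hydroxy-14,15-dinorlabd-7-en-6-one | CC1=CC(=O)[C@H]2C(C)(C)CCC[C@]2(C)[C@@]13CC[C@H](CO)O3 | intermediate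
12 | 16-O-(tosylhydrazonoacetyl) ester of 11 | CC1=CC(=O)[C@H]2C(C)(C)CCC[C@]2(C)[C@@]13CC[C@H](COC(=O)C=NNS(=O)(=O)c4ccc(C)cc4)O3 | intermediate
13 | 16-O-diazoacetate of 11 | CC1=CC(=O)[C@H]2C(C)(C)CCC[C@]2(C)[C@@]13CC[C@H](COC(=O)C=[N+]=[N-])O3 | intermediate
14 | (13S)-9α,13-epoxy-6-oxolabd-7-en-15,16-olide | CC1=CC(=O)[C@H]2C(C)(C)CCC[C@]2(C)[C@@]13CC[C@@]4(CC(=O)OC4)O3 | intermediate
15 | (13S)-9α,13:15,16-diepoxylabd-7-ene-6β,15-diol (both C15 epimers) | CC1=C[C@@H](O)[C@H]2C(C)(C)CCC[C@]2(C)[C@@]13CC[C@@]4(CC(O)OC4)O3 | intermediate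
16 | 7β,8β-osmate ester of 15, TMEDA adduct | CN(C)CCN(C)C.O=[Os]4(=O)O[C@H]1[C@@H](O)[C@H]2C(C)(C)CCC[C@]2(C)[C@@]2(CC[C@@]3(CC(O)OC3)O2)[C@@]1(C)O4 | intermediate
17 | (13S)-9α,13:15,16-diepoxy-15-methoxylabdane-6β,7β,8β-triol | O[C@H]1[C@@H](O)[C@H]2C(C)(C)CCC[C@]2(C)[C@@]2(CC[C@@]3(CC(OC)OC3)O2)[C@@]1(C)O | intermediate
18 | (13S)-7β-acetoxy-9α,13:15,16-diepoxy-15-methoxylabdane-6β,8β-diol | CC(=O)O[C@H]1[C@@H](O)[C@H]2C(C)(C)CCC[C@]2(C)[C@@]2(CC[C@@]3(CC(OC)OC3)O2)[C@@]1(C)O | intermediate
19 | (13S)-7β-acetoxy-9α,13:15,16-diepoxy-8β-hydroxy-15-methoxylabdan-6-one | CC(=O)O[C@H]1C(=O)[C@H]2C(C)(C)CCC[C@]2(C)[C@@]2(CC[C@@]3(CC(OC)OC3)O2)[C@@]1(C)O | intermediate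
20 | (13S)-7β-acetoxy-9α,13:15,16-diepoxy-8β,15-dihydroxylabdan-6-one | CC(=O)O[C@H]1C(=O)[C@H]2C(C)(C)CCC[C@]2(C)[C@@]2(CC[C@@]3(CC(O)OC3)O2)[C@@]1(C)O | intermediate
21 | (13S)-7β-acetoxy-9α,13:15,16-diepoxy-8β-hydroxylabd-14-en-6-one | CC(=O)O[C@H]1C(=O)[C@H]2C(C)(C)CCC[C@]2(C)[C@@]2(CC[C@@]3(C=COC3)O2)[C@@]1(C)O | target

**Step count**
Total steps: 14. Longest linear sequence: 14 steps (1 to 21).

**Steps most likely to fail**

Step 8. The carbenoid may be captured by the lone pairs of the ring oxygen O9 (oxonium ylide, then 1,2-shift) or may dimerise in place of inserting. The fallback sets out from 11 and keeps the C–H insertion but uses an acceptor/acceptor carbenoid on a traceless malonate tether. Esterification of 11 with monoallyl malonate (DCC, DMAP) would give the mixed malonate F1, and diazo transfer (p-acetamidobenzenesulfonyl azide, Et3N) the diazomalonate F2. Rh2(OAc)4 in CH2Cl2 at 40 °C would give the allyl ester lactone F3 by insertion into the same C13–H bond with retention. Pd(OAc)2/PPh3 with HCO2H/Et3N would then remove the allyl group and decarboxylate, which comes back to the route at 14.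

Step 6. The C13 alkoxyl radical may undergo β-scission toward C16, or the carbinol may be oxidised, in place of the 1,5-hydrogen transfer. The fallback sets out from 7 and makes the C9–O bond by polar chemistry, with C13 entered in the mirror-image configuration because the ring is then closed with inversion. Hydrogenation of 7 with RuBr2[(S)-BINAP] would give the (13S)-diol F4, and Mitsunobu cyclodehydration (PPh3, DIAD) the terminal epoxide F5. KOt-Bu and O2 in the presence of P(OEt)3 would oxygenate the γ-carbon C9 of the enone on its α-face through the hydroperoxide F6 to the 9α-alcohol F7. Camphorsulfonic acid would then let the tertiary hydroxyl open the epoxide at C13 (5-exo, inversion), which gives 11 with its C16 hydroxyl free and rejoins the route there.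

Step 10. Osmylation may occur on the α-face, or not at all at the hindered trisubstituted alkene. The fallback sets out from 15 and reaches the 7β,8β-dioxygenation by epoxidation, trans-diaxial opening and epimerisation. Acetalisation (MeOH, PPTS) would give the methyl acetal F8, and hydroxyl-directed epoxidation (VO(acac)2, t-BuOOH) the 7β,8β-epoxide F9. Opening with CsOAc at the secondary carbon C7 from the α-face (Fürst–Plattner) would give the 7α-acetoxy-6β,8β-diol F10, and Dess–Martin oxidation the 6-ketone F11. DBU would then epimerise the axial 7α-acetate to the equatorial 7β-acetate, which is 19.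

**Further compounds**
F1 | step 8 | 16-O-(allyloxycarbonylacetyl) ester of 11 | CC1=CC(=O)[C@H]2C(C)(C)CCC[C@]2(C)[C@@]13CC[C@H](COC(=O)CC(=O)OCC=C)O3
F2 | step 8 | 16-O-(allyloxycarbonyl)diazoacetyl ester of 11 | CC1=CC(=O)[C@H]2C(C)(C)CCC[C@]2(C)[C@@]13CC[C@H](COC(=O)C(=[N+]=[N-])C(=O)OCC=C)O3
F3 | step 8 | 14-allyloxycarbonyl derivative of lactone 14 (C14 epimers) | CC1=CC(=O)[C@H]2C(C)(C)CCC[C@]2(C)[C@@]13CC[C@@]4(C(C(=O)OCC=C)C(=O)OC4)O3
F4 | step 6 | (13S)-13,16-dihydroxy-14,15-dinorlabd-7-en-6-one | CC1=CC(=O)[C@H]2C(C)(C)CCC[C@]2(C)[C@H]1CC[C@@H](CO)O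
F5 | step 6 | (13S)-13,16-epoxy-14,15-dinorlabd-7-en-6-one | CC1=CC(=O)[C@H]2C(C)(C)CCC[C@]2(C)[C@H]1CC[C@H]3CO3
F6 | step 6 | (13S)-13,16-epoxy-9α-hydroperoxy-14,15-dinorlabd-7-en-6-one | CC1=CC(=O)[C@H]2C(C)(C)CCC[C@]2(C)[C@@]1(OO)CC[C@H]3CO3
F7 | step 6 | (13S)-13,16-epoxy-9α-hydroxy-14,15-dinorlabd-7-en-6-one | CC1=CC(=O)[C@H]2C(C)(C)CCC[C@]2(C)[C@@]1(O)CC[C@H]3CO3
F8 | step 10 | (13S)-9α,13:15,16-diepoxy-15-methoxylabd-7-en-6β-ol | CC1=C[C@@H](O)[C@H]2C(C)(C)CCC[C@]2(C)[C@@]13CC[C@@]4(CC(OC)OC4)O3
F9 | step 10 | (13S)-7β,8β:9α,13:15,16-triepoxy-15-methoxylabdan-6β-ol | C[C@]12O[C@H]1[C@@H](O)[C@H]3C(C)(C)CCC[C@]3(C)[C@@]24CC[C@@]5(CC(OC)OC5)O4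
F10 | step 10 | (13S)-7α-acetoxy-9α,13:15,16-diepoxy-15-methoxylabdane-6β,8β-diol | CC(=O)O[C@@H]1[C@@H](O)[C@H]2C(C)(C)CCC[C@]2(C)[C@@]2(CC[C@@]3(CC(OC)OC3)O2)[C@@]1(C)O
F11 | step 10 | (13S)-7α-acetoxy-9α,13:15,16-diepoxy-8β-hydroxy-15-methoxylabdan-6-one | CC(=O)O[C@@H]1C(=O)[C@H]2C(C)(C)CCC[C@]2(C)[C@@]2(CC[C@@]3(CC(OC)OC3)O2)[C@@]1(C)O
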